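Multiply first. Your hunch, that a stronger flask is the same flask run faster, can be tested on the two runs, and I would carry one number from it: 1440 M·min, your flask's starting concentration times time. Call it the clock, the reduced time of second-order kinetics. If every step takes two partners and the equivalents stay fixed, each rate grows with the square of the concentration, so percentages follow the clock.

| setting | delta | beta | flask |
|---|---|---|---|
| starting material | 0.40 M | 0.60 M | 0.80 M |
| reagent | 2 equiv | 2 equiv | 2.00 equiv |
| remark | run made earlier | run made earlier |  |
| time |  |  | 30 h |

- delta (time / h: single product / %, triple product / %, starting material / %): 2.50: 31.1, 2.3, 63.0; 8.00: 42.4, 13.0, 32.1; 12.0: 41.5, 18.6, 25.2; 20.0: 36.3, 19.7, 17.7; 30.0: 30.5, 16.5, 10.4; 40.0: 25.9, 14.4, 7.1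
- beta (time / h: single product / %, triple product / %, starting material / %): 3.00: 37.1, 5.6, 48.4; 5.00: 42.5, 13.3, 35.0; 8.00: 39.9, 18.5, 24.5; 12.0: 37.1, 21.7, 16.7; 20.0: 31.8, 17.2, 12.0; 40.0: 21.4, 13.0, 5.4

(each reading ± 1 percentage point)

- a reading or a percentage of triple product counts all its forms, free or not

1. equivalents of reagent to starting material, everything else as given, that leave most single product at 30 h
2. the amount of single product then, in percent of the starting material charged
3. the amount of single product with the amounts as given

Delta at 12.0 h and beta at 8.00 h share a clock of 288 M·min and read 41.5% and 39.9% single product. At 720 M·min they read 30.5% and 31.8%, so the gaps are of the order of the scatter of 1 percentage point. Your flask's clock is beta's at 40.0 h, its last reading, so I commit to 21.4% for the recipe as given, give or take that scatter. The clock holds equivalents fixed, so I have no reckoning of my own for the best charge.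

The forecast gives 23% for the recipe, higher than my reading, with a range of 20% to 26%. It puts the best charge at 1.3 equiv, leaving 28%, on the ground that “Less reagent should stop the reaction near the single-product peak”.

The simulation gives 23.5% for the recipe, 2.1 points above my reading, and a best charge of 0.974 equiv, leaving 41.2%.

    starting material + reagent → single product + by-product (k = 0.00430 M⁻¹ min⁻¹)
    reagent + single product → double product + by-product (k = 0.00340 M⁻¹ min⁻¹)
    reagent + double product ⇌ triple product + by-product (K = 1.30, k = 0.0110 M⁻¹ min⁻¹)
    reagent + triple product ⇌ idle adduct, settled at all times (K = 4.90 M⁻¹)

In your flask, single product's half-life by its step to double product was 3.2 h at 1.85 h, which is 152 M·min on the clock, shorter than the 1440 M·min the flask runs. At 30.0 h reagent went to starting material at 0.34 of the rate at which it went to single product, and the flask held 23.5% single product against 57.2% double product. The same recipe at 0.32 M runs a clock of 576 M·min, which is delta at 24.0 h; between delta's 36.3% and 30.5% that reads 34.0%, and that flask holds 33.7%.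

The numbers in the tables are calculated for an exercise, noise included.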